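**Plan**

- Retrosynthesis: the dihydropyran is cut at its spiro C–O bond and at its CH2–CH(isopropyl) bond (retro hetero-Diels–Alder), giving (1R,5R)-β-pinene, 2-methylpropanal and syncarpic acid. The pinene, with its CH2 bridge written as C=O, is then cut at two cyclobutane bonds (retro [2+2]): carbonyl carbon to the bridgehead remote from the spiro carbon, and CMe2 to the bridgehead next to it. This leads to an acyclic vinylketene from (2E)-geranic acid.
- Enabling feature: in the bicyclo[3.1.1]heptane the one-carbon CH2 bridge lies between two bridgehead CH groups and faces a CMe2 bridge. This is the pattern left by a ketene carbon that has added across a Me2C=CH alkene; the spiro carbon is the old C3 of the geranyl chain.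
- Forward: acid chloride, then one operation that closes the cyclobutanone and the six-membered ring together; resolution of the bicyclic ketone; Wolff–Kishner reduction to the pinene. In a side line, dearomatising fourfold C-methylation of 2,4,6-trihydroxyacetophenone and deacetylation give syncarpic acid. Last, Knoevenagel condensation and hetero-Diels–Alder reaction build the pyran ring and the spiro junction.
- Stereochemistry: the relative configuration of the bridgeheads is forced by the ring; their absolute configuration comes from separating diastereomeric adducts with an enantiopure sulfoximine. The spiro centre comes from attack of the heterodiene anti to the CMe2 bridge. The isopropyl-bearing centre comes from the orientation of the cycloaddition, with chromatographic removal of its epimer.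

Key step: step 2

Assumption: (2E)-geranic acid is used isomerically pure; any Z acid would lead to the endocyclic alkene isomer of the bicyclic ketone, which would be removed by chromatography after step 2.
Assumption: the target needs the (1R,5R) pinane unit (the dextrorotatory β-pinene series); the adduct of step 3 that contains the (1R,5S) ketone would be identified by X-ray analysis, the sulfur configuration serving as internal reference.

**Route**

Step 1
Reactants: 1 (2E)-3,7-dimethylocta-2,6-dienoic acid (geranic acid)
Product: 2 (2E)-3,7-dimethylocta-2,6-dienoyl chloride
Conditions: (COCl)2, DMF (cat.), CH2Cl2, 0 °C to rt; evaporate, use crude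
Reagents that add atoms: oxalyl chloride, ClC(=O)C(=O)Cl
Why: Acid chloride formation through chloroiminium (Vilsmeier-type) activation should proceed at or below room temperature with only gaseous by-products, so that the E geometry of the conjugated double bond and the remote trisubstituted alkene stay untouched.

Step 2
Reactants: 2 (2E)-3,7-dimethylocta-2,6-dienoyl chloride
Product: 4 racemic 7,7-dimethyl-2-methylidenebicyclo[3.1.1]heptan-6-one, via vinylketene 3 (not isolated)
Conditions: Et3N, toluene, 110 °C, slow addition of 2 (about 0.01 M)
Reagents that add atoms: none
Why: Et3N removes HCl from 2 in a 1,4-sense (deprotonation of the C3 methyl group, which lies cis to the acyl group in the E isomer) to give the cross-conjugated vinylketene 3, whose ketene unit then adds to the remote trisubstituted alkene in a thermal, concerted but asynchronous [2+2] cycloaddition. The closest known reaction type is the intramolecular ketene–alkene [2+2] cycloaddition of an unsaturated acid chloride under amine base, which is established for this kind of vinylketene with a three-atom tether. Two rings close at once: the leading bond from the electrophilic ketene carbonyl carbon to the alkene CH closes the six-membered carbocycle in a 6-exo sense, and the second bond from the ketene α-carbon to the CMe2 terminus closes the cyclobutanone across that ring (bridged, not fused, mode). The two new stereocentres are the bridgeheads; their relative configuration is fixed by the geometry of the one-atom bridges, and because 2 carries no stereochemical element the product is racemic, the absolute configuration being selected in steps 3 and 4. The step needs bridged over fused regiochemistry, which the gem-dimethyl terminus secures because the alkene carbon better able to carry positive charge (CMe2) bonds to the ketene α-carbon while the less substituted CH attacks the carbonyl carbon; it also needs the exocyclic rather than the endocyclic alkene, which the E geometry of 2 should secure. Ring closure over ketene dimerisation is secured by slow addition into hot dilute base.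

Step 3
Reactants: 4 racemic 7,7-dimethyl-2-methylidenebicyclo[3.1.1]heptan-6-one; 5 (S)-N,S-dimethyl-S-phenylsulfoximine
Product: 6 β-hydroxysulfoximine adduct of the (1R,5S) enantiomer of 4 (sulfoximinylmethyl group over the three-carbon bridge, hydroxyl on the opposite face of the cyclobutane, S configuration at sulfur)
Conditions: 5, n-BuLi, THF, −78 °C; then 4, −78 °C; H2O at −78 °C; SiO2 chromatography or crystallisation
Reagents that add atoms: none
Why: 1,2-Addition of the α-lithiated sulfoximine to the strained, non-enolisable cyclobutanone (resolution of a ketone through diastereomeric β-hydroxysulfoximines) should be fast at −78 °C; the new carbinol centre is expected to arise from attack on the carbonyl face over the three-carbon bridge, because the opposite face is blocked across the four-membered ring by the exo methyl group of the CMe2 bridge, and the fixed sulfur stereocentre makes the adducts of the two enantiomers of 4 diastereomers, of which the one built from the (1R,5S) ketone is kept.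

Step 4
Reactants: 6 β-hydroxysulfoximine adduct
Product: 7 (1R,5S)-7,7-dimethyl-2-methylidenebicyclo[3.1.1]heptan-6-one
Conditions: xylene, 130 °C; bulb-to-bulb distillation
Reagents that add atoms: none
Why: Heating a β-hydroxysulfoximine reverses the addition through proton transfer from O–H to the sulfoximine nitrogen and C–C cleavage under neutral conditions that touch neither bridgehead, so the ketone should be released with the configuration selected in step 3 while the carbinol centre is erased.

Step 5
Reactants: 7 (1R,5S)-7,7-dimethyl-2-methylidenebicyclo[3.1.1]heptan-6-one
Product: 9 (1R,5R)-6,6-dimethyl-2-methylidenebicyclo[3.1.1]heptane, via hydrazone 8 (not isolated)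
Conditions: N2H4·H2O, KOH, diethylene glycol, 130 °C then 200 °C, product distilled out as formed
Reagents that add atoms: none
Why: Wolff–Kishner reduction: the hydrazone 8 is deprotonated, tautomerises to the diazene and loses N2 to leave the CH2 bridge; the bridgeheads cannot enolise (Bredt's rule), so their configuration is kept, and distilling the volatile hydrocarbon out limits base-induced migration of the exocyclic double bond.

Step 6
Reactants: 10 1-(2,4,6-trihydroxyphenyl)ethanone
Product: 11 2-acetyl-3-hydroxy-4,4,6,6-tetramethylcyclohex-2-ene-1,5-dione
Conditions: NaOMe, MeI, MeOH, 0 °C to reflux; then aq. HCl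
Reagents that add atoms: iodomethane, CI
Why: Fourfold C-methylation of the phloroglucinol nucleus: the phenoxide reacts as a carbon nucleophile at the two free ring positions, each of which is alkylated twice because the first methylation leaves an enolisable 1,3-dicarbonyl unit, so the arene is dearomatised to the enolised β-triketone while the acetyl group blocks the third position.

Step 7
Reactants: 11 2-acetyl-3-hydroxy-4,4,6,6-tetramethylcyclohex-2-ene-1,5-dione
Product: 12 2,2,4,4-tetramethylcyclohexane-1,3,5-trione (syncarpic acid)
Conditions: 6 M aq. HCl, reflux
Reagents that add atoms: none
Why: Acid-promoted retro-Claisen cleavage of the exocyclic acyl group of a 2-acyl-1,3-dione (hydration of the acetyl carbonyl group, then C–C fragmentation) should remove the acetyl group as acetic acid and leave the cyclic trione.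

Step 8
Reactants: 9 (1R,5R)-6,6-dimethyl-2-methylidenebicyclo[3.1.1]heptane; 12 syncarpic acid; 13 2-methylpropanal
Product: 15 (1'S,2S,4R,5'R)-6,6,6',6',8,8-hexamethyl-4-(propan-2-yl)-3,4-dihydrospiro[chromene-2,2'-bicyclo[3.1.1]heptane]-5,7(6H,8H)-dione, via alkylidene trione 14 (not isolated)
Conditions: 12, 13, ethylenediammonium diacetate (cat.), toluene, rt; then 9, 80 °C, sealed tube; SiO2 chromatography
Reagents that add atoms: none
Why: Domino Knoevenagel condensation and hetero-Diels–Alder reaction with inverse electron demand: the 2-alkylidene-1,3-dione 14 reacts as an electron-poor 1-oxadiene whose alkylidene carbon bonds to the CH2 terminus of the alkene and whose oxygen bonds to the quaternary carbon; the heterodiene should approach the exocyclic alkene from the face of the CH2 bridge, anti to the CMe2 bridge, which sets the spiro centre (S), while the isopropyl-bearing centre (R) follows from the orientation in which the bridgehead side of the alkene lies under the heterodiene, its epimer being expected as a co-product that is removed by chromatography.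

**Compound list**

1 | (2E)-3,7-dimethylocta-2,6-dienoic acid (geranic acid) | CC(C)=CCC/C(C)=C/C(=O)O | starting material
2 | (2E)-3,7-dimethylocta-2,6-dienoyl chloride | CC(C)=CCC/C(C)=C/C(=O)Cl | intermediate
3 | 7-methyl-3-methylideneocta-1,6-dien-1-one (vinylketene, not isolated) | CC(C)=CCCC(=C)C=C=O | intermediate
4 | racemic 7,7-dimethyl-2-methylidenebicyclo[3.1.1]heptan-6-one (both enantiomers; no descriptors are written because the ring fixes the relative configuration of the bridgeheads) | C=C1CCC2C(=O)C1C2(C)C | intermediate
5 | (S)-N,S-dimethyl-S-phenylsulfoximine | CN=[S@@](C)(=O)c1ccccc1 | starting material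
6 | (S)-N-methyl-S-phenyl-S-[(6-hydroxy-7,7-dimethyl-2-methylidenebicyclo[3.1.1]heptan-6-yl)methyl]sulfoximine, adduct of the (1R,5S) ketone, CH2S group over the three-carbon bridge | C=C1CC[C@@H]2[C@](O)(C[S@@](=O)(=NC)c3ccccc3)[C@H]1C2(C)C | intermediate
7 | (1R,5S)-7,7-dimethyl-2-methylidenebicyclo[3.1.1]heptan-6-one | C=C1CC[C@@H]2C(=O)[C@H]1C2(C)C | intermediate
8 | hydrazone of 7 (not isolated) | C=C1CC[C@@H]2C(=NN)[C@H]1C2(C)C | intermediate
9 | (1R,5R)-6,6-dimethyl-2-methylidenebicyclo[3.1.1]heptane ((+)-β-pinene) | C=C1CC[C@@H]2C[C@H]1C2(C)C | intermediate
10 | 1-(2,4,6-trihydroxyphenyl)ethanone | CC(=O)c1c(O)cc(O)cc1O | starting material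
11 | 2-acetyl-3-hydroxy-4,4,6,6-tetramethylcyclohex-2-ene-1,5-dione | CC(=O)C1=C(O)C(C)(C)C(=O)C(C)(C)C1=O | intermediate
12 | 2,2,4,4-tetramethylcyclohexane-1,3,5-trione (syncarpic acid) | O=C1CC(=O)C(C)(C)C(=O)C1(C)C | intermediate
13 | 2-methylpropanal | CC(C)C=O | starting material
14 | 2,2,4,4-tetramethyl-6-(2-methylpropylidene)cyclohexane-1,3,5-trione (not isolated) | CC(C)C=C1C(=O)C(C)(C)C(=O)C(C)(C)C1=O | intermediate
15 | (1'S,2S,4R,5'R)-6,6,6',6',8,8-hexamethyl-4-(propan-2-yl)-3,4-dihydrospiro[chromene-2,2'-bicyclo[3.1.1]heptane]-5,7(6H,8H)-dione | CC(C)[C@H]1C[C@]2(CC[C@@H]3C[C@H]2C3(C)C)OC2=C1C(=O)C(C)(C)C(=O)C2(C)C | target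

**Step count and risks**

Total step count: 8 (steps 1 to 5 and 8 in the main line, steps 6 and 7 in the side line). Longest linear sequence: 6 steps (1, 2, 3, 4, 5, 8).

Steps most likely to fail:

Step 3 (with the release in step 4). The two diastereomeric adducts may not separate. Addition may occur on both faces of the carbonyl group, so that four adducts form. The lithium alkoxide of the strained cyclobutanol may fragment toward the allylic bridgehead before the quench. The thermal release may be sluggish because addition to a cyclobutanone relieves strain. The fallback sets out from 4 and comes back at 7. Ketalisation of 4 with (2R,3R)-butane-2,3-diol (as its bis(trimethylsilyl) ether, Me3SiOTf cat., CH2Cl2, −78 °C) creates no new stereocentre and should give just two diastereomers. These are the (4R,5R)-4,5-dimethyl-1,3-dioxolane ketal of the (1R,5S) ketone F1 and the corresponding ketal of the (1S,5R) ketone F2, which would be separated by chromatography. Mild acid hydrolysis of F1 (pyridinium p-toluenesulfonate in wet acetone, or dilute aq. HCl in THF) then gives 7.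

Step 8. The two orientations of the heterodiene over the alkene may be poorly discriminated, so that much of the epimer at the isopropyl-bearing carbon forms. The strained alkene may isomerise or rearrange through a cation under the ammonium acetate catalyst at 80 °C. Compound 14 may condense with itself. The fallback sets out from 12 and 13 and comes back at 15. Organocatalytic reductive alkylation of 12 with 13 (Hantzsch ester, L-proline cat., CH2Cl2, rt) gives 3-hydroxy-4,4,6,6-tetramethyl-2-(2-methylpropyl)cyclohex-2-ene-1,5-dione F3. C-Selenenylation (PhSeCl, pyridine, CH2Cl2, 0 °C) gives 2,2,4,4-tetramethyl-6-(2-methylpropyl)-6-(phenylselanyl)cyclohexane-1,3,5-trione F4. Oxidation at selenium (O3, CH2Cl2, −78 °C, then purge), addition of 9 and pyridine, and warming to room temperature should release 14 by selenoxide syn-elimination under neutral, water-free conditions. The cycloaddition to 15 can then run at or near room temperature, where the kinetic preference between the two orientations should be larger and the alkene is not exposed to acid.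

Step 5. Hydroxide may attack the strained, non-enolisable cyclobutanone and cleave the ring before the hydrazone forms. The exocyclic double bond may migrate into the ring under the hot basic conditions. The volatile product may be lost. The fallback sets out from 7 and comes back at 9. Condensation with TsNHNH2 (EtOH, rt) gives the 4-methylbenzenesulfonylhydrazone of 7 F5. Reduction with catecholborane (CHCl3, 0 °C) and then NaOAc·3H2O at reflux expels sulfinate and N2 from the derived diazene and should give 9 without strong base or high temperature.

Further compounds
F1 | step 3 | (4R,5R)-4,5-dimethyl-1,3-dioxolane ketal of (1R,5S)-7,7-dimethyl-2-methylidenebicyclo[3.1.1]heptan-6-one | C=C1CC[C@@H]2C3(O[C@H](C)[C@@H](C)O3)[C@H]1C2(C)C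
F2 | step 3 | (4R,5R)-4,5-dimethyl-1,3-dioxolane ketal of (1S,5R)-7,7-dimethyl-2-methylidenebicyclo[3.1.1]heptan-6-one | C=C1CC[C@H]2C3(O[C@H](C)[C@@H](C)O3)[C@@H]1C2(C)C
F3 | step 8 | 3-hydroxy-4,4,6,6-tetramethyl-2-(2-methylpropyl)cyclohex-2-ene-1,5-dione | CC(C)CC1=C(O)C(C)(C)C(=O)C(C)(C)C1=O
F4 | step 8 | 2,2,4,4-tetramethyl-6-(2-methylpropyl)-6-(phenylselanyl)cyclohexane-1,3,5-trione | CC(C)CC1([Se]c2ccccc2)C(=O)C(C)(C)C(=O)C(C)(C)C1=O
F5 | step 5 | 4-methylbenzenesulfonylhydrazone of (1R,5S)-7,7-dimethyl-2-methylidenebicyclo[3.1.1]heptan-6-one | C=C1CC[C@@H]2C(=NNS(=O)(=O)c3ccc(C)cc3)[C@H]1C2(C)C
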